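Locants (tetralin): C1 CHMe, C2 CHOAc, C3 CH2, C4 CH bearing the side chain, C4a/C8a ring fusion, C5/C7 aryl CH, C6 C–CH2OAc, C8 C–OH, C11 side-chain CHMe.
Enabling feature: around the benzene ring C4a–C5–C6–C7–C8–C8a the substituents read bridge, H, CH2OAc, H, O, bridge. The ring therefore divides into three alkyne units (C4a≡C5, C6≡C7, C8≡C8a), and the outer two are already joined by the saturated C1–C2–C3–C4 half of the cyclohexane ring.
Cuts: C8–O goes back to C8–B and then C8–Br. C4a–C8a, C5–C6 and C7–C8 are then cut together to give a bromo-1,7-diyne and propargyl acetate. Finally C8a≡C8 and C4a≡C5 (aldehyde homologations), C1–C2 (aldol) and C3–C4 (enolate alkylation) lead back to (S)-citronellic acid.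
Forward: the open chain grows C11 → C4 → C3/C2 → C1/C8a with all four stereocentres in place. One operation then closes the carbocycle (metallacycle stage) and the benzene ring (insertion/elimination), and the phenol is unmasked last.
Stereochemistry: C11 comes from the chiral pool, C4 from an (S)-benzyloxazolidinone-directed alkylation, and C1 and C2 from an (R)-benzyloxazolidinone boron syn-aldol. The ring-forming step creates no stereocentre and disturbs none.

Key step: step 14

Remark: (S)-citronellic acid is taken as the purchased entry point (it is the oxidation product of (S)-citronellal), and its enantiopurity fixes that of C11.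

Step 1
Reactants: 1 (S)-citronellic acid; 2 (S)-4-benzyloxazolidin-2-one
Product: 4 (S)-4-benzyl-3-[(S)-3,7-dimethyloct-6-enoyl]oxazolidin-2-one, via mixed pivalic anhydride 3 (not isolated)
Conditions: PivCl, Et3N, THF, −20 °C; then LiCl, 2, −20 °C → rt
Reagents that add atoms: pivaloyl chloride, CC(C)(C)C(=O)Cl (its acyl group is carried only by 3)
Why: Mixed-anhydride N-acylation of an Evans oxazolidinone, in which the tert-butyl group shields the pivaloyl carbonyl of 3 so that LiCl-activated 2 attacks only the citronelloyl carbonyl, and C11 (β to the carbonyl) is not at risk.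

Step 2
Reactants: 4 (S)-4-benzyl-3-[(S)-3,7-dimethyloct-6-enoyl]oxazolidin-2-one; 5 tert-butyl bromoacetate
Product: 7 tert-butyl (3S,4S)-3-{[(S)-4-benzyl-2-oxooxazolidin-3-yl]carbonyl}-4,8-dimethylnon-7-enoate, via sodium (Z)-enolate 6 (not isolated)
Conditions: NaHMDS, THF, −78 °C; then 5, −78 → −40 °C
Reagents that add atoms: NaHMDS, [Na+].C[Si](C)(C)[N-][Si](C)(C)C (sodium is carried only by 6)
Why: Evans asymmetric alkylation forms C3–C4, because the benzyl group blocks one face of the chelated (Z)-enolate 6 and the reactive α-bromo ester is taken up on the opposite face, which sets C4 as S with the auxiliary overriding the small bias of C11.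

Step 3
Reactants: 7 tert-butyl (3S,4S)-3-{[(S)-4-benzyl-2-oxooxazolidin-3-yl]carbonyl}-4,8-dimethylnon-7-enoate
Product: 8 tert-butyl (3S,4S)-3-(hydroxymethyl)-4,8-dimethylnon-7-enoate
Conditions: LiBH4, MeOH (1 equiv), Et2O, 0 °C; pH 7 quench
Reagents that add atoms: none
Why: Reductive removal of the auxiliary with LiBH4 works because the activated exocyclic imide carbonyl is reduced far faster than the hindered tert-butyl ester, C4 is never enolised, and a cold neutral quench should keep the γ-hydroxy ester from lactonising.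

Step 4
Reactants: 8 tert-butyl (3S,4S)-3-(hydroxymethyl)-4,8-dimethylnon-7-enoate
Product: 9 tert-butyl (3S,4S)-3-formyl-4,8-dimethylnon-7-enoate
Conditions: DMP, CH2Cl2, 0 °C → rt
Reagents that add atoms: none
Why: Dess–Martin oxidation stops at the aldehyde under near-neutral conditions that leave the trisubstituted alkene, the tert-butyl ester and the α-stereocentre C4 untouched.

Step 5
Reactants: 9 tert-butyl (3S,4S)-3-formyl-4,8-dimethylnon-7-enoate
Product: 10 tert-butyl (3S,4S)-3-ethynyl-4,8-dimethylnon-7-enoate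
Conditions: MeC(O)C(N2)P(O)(OMe)2, K2CO3, MeOH, 0 °C → rt
Reagents that add atoms: dimethyl (1-diazo-2-oxopropyl)phosphonate (Ohira–Bestmann reagent), CC(=O)C(=[N+]=[N-])P(=O)(OC)OC
Why: The Ohira–Bestmann variant of the Seyferth–Gilbert homologation turns the formyl carbon into C4a and adds C5, under carbonate/methanol conditions that α-branched aldehydes and tert-butyl esters routinely tolerate without epimerisation or transesterification.

Step 6
Reactants: 10 tert-butyl (3S,4S)-3-ethynyl-4,8-dimethylnon-7-enoate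
Product: 12 (3S,4S)-3-ethynyl-4,8-dimethylnon-7-enal, via aluminium hemiacetal 11 (not isolated)
Conditions: DIBAL-H (1.1 equiv), CH2Cl2, −78 °C; Rochelle salt
Reagents that add atoms: DIBAL-H, CC(C)C[AlH]CC(C)C (aluminium and isobutyl groups are carried only by 11)
Why: In this partial ester reduction with DIBAL-H the crowded tert-butyl aluminium hemiacetal 11 does not collapse at −78 °C before the quench, so reduction should stop at the C2 aldehyde, and neither alkyne nor alkene is hydroaluminated at this temperature.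

Step 7
Reactants: 12 (3S,4S)-3-ethynyl-4,8-dimethylnon-7-enal; 13 (R)-4-benzyl-3-propionyloxazolidin-2-one
Product: 16 (R)-4-benzyl-3-[(2R,3S,5S,6S)-5-ethynyl-3-hydroxy-2,6,10-trimethylundec-9-enoyl]oxazolidin-2-one, via boron (Z)-enolate 14 (not isolated), via boron aldolate 15 (not isolated)
Conditions: 13, n-Bu2BOTf, Et3N, CH2Cl2, 0 °C; then 12, −78 → 0 °C; then pH 7 buffer, MeOH, 30% H2O2, 0 °C
Reagents that add atoms: dibutylboron triflate, CCCCB(CCCC)OS(=O)(=O)C(F)(F)F (boron and butyl groups are carried only by 14 and 15)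
Why: The Evans boron syn-aldol forms C1–C2 through a closed Zimmerman–Traxler chair of the (Z)-enolate 14, which gives the syn relationship, while the (R)-benzyl auxiliary selects the enolate face that sets the 2R,3S pair (C1 and C2 of the target), and the remote C4 centre of the α-unbranched aldehyde has no say.

Step 8
Reactants: 16 (R)-4-benzyl-3-[(2R,3S,5S,6S)-5-ethynyl-3-hydroxy-2,6,10-trimethylundec-9-enoyl]oxazolidin-2-one
Product: 17 (2R,3S,5S,6S)-5-ethynyl-3-hydroxy-N-methoxy-N,2,6,10-tetramethylundec-9-enamide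
Conditions: MeNH(OMe)·HCl, AlMe3, CH2Cl2, −10 °C → rt
Reagents that add atoms: N,O-dimethylhydroxylamine hydrochloride, CNOC.Cl
Why: In this Weinreb transamidation with an aluminium amide the free β-hydroxyl binds aluminium and directs attack to the exocyclic carbonyl, so the auxiliary leaves without retro-aldol or epimerisation at C1.

Step 9
Reactants: 17 (2R,3S,5S,6S)-5-ethynyl-3-hydroxy-N-methoxy-N,2,6,10-tetramethylundec-9-enamide
Product: 18 (2R,3S,5S,6S)-3-(tert-butyldimethylsilyloxy)-5-ethynyl-N-methoxy-N,2,6,10-tetramethylundec-9-enamide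
Conditions: TBSOTf, 2,6-lutidine, CH2Cl2, 0 °C
Reagents that add atoms: tert-butyldimethylsilyl triflate, CC(C)(C)[Si](C)(C)OS(=O)(=O)C(F)(F)F
Why: Silyl triflate/lutidine silylation of the hindered secondary alcohol masks C2–O against DIBAL-H and PPh3/CBr4 with a group that fluoride will remove in step 12.

Step 10
Reactants: 18 (2R,3S,5S,6S)-3-(tert-butyldimethylsilyloxy)-5-ethynyl-N-methoxy-N,2,6,10-tetramethylundec-9-enamide
Product: 20 (2R,3S,5S,6S)-3-(tert-butyldimethylsilyloxy)-5-ethynyl-2,6,10-trimethylundec-9-enal, via chelated aluminium adduct 19 (not isolated)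
Conditions: DIBAL-H, THF, −78 °C; Rochelle salt
Reagents that add atoms: DIBAL-H, CC(C)C[AlH]CC(C)C (aluminium and isobutyl groups are carried only by 19)
Why: In this Weinreb amide reduction the N-methoxy chelate 19 survives until the quench, so no over-reduction occurs, and the α-methyl aldehyde is carried on at once to protect C1.

Step 11
Reactants: 20 (2R,3S,5S,6S)-3-(tert-butyldimethylsilyloxy)-5-ethynyl-2,6,10-trimethylundec-9-enal
Product: 21 (3S,4S,6S,7S)-1,1-dibromo-4-(tert-butyldimethylsilyloxy)-6-ethynyl-3,7,11-trimethyldodeca-1,10-diene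
Conditions: CBr4, PPh3, 2,6-lutidine, CH2Cl2, 0 °C
Reagents that add atoms: carbon tetrabromide, BrC(Br)(Br)Br
Why: Ramirez dibromo-olefination (the first half of a Corey–Fuchs sequence) adds C8 with a non-basic ylide that does not epimerise C1, whose descriptor changes from R to S only through CIP priorities, while lutidine protects the silyl ether from adventitious HBr.

Step 12
Reactants: 21 (3S,4S,6S,7S)-1,1-dibromo-4-(tert-butyldimethylsilyloxy)-6-ethynyl-3,7,11-trimethyldodeca-1,10-diene
Product: 23 (3S,4S,6S,7S)-1-bromo-6-ethynyl-3,7,11-trimethyldodec-10-en-1-yn-4-ol, via hydroxy dibromoalkene 22 (not isolated)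
Conditions: TBAF·3H2O, DMF, rt, then 60 °C
Reagents that add atoms: none
Why: Fluoride first cleaves the silyl ether at room temperature and, on warming, wet TBAF acts as the mild base of the known TBAF-mediated dehydrobromination of 1,1-dibromoalkenes (anti E2), so bromine is placed on C8 without any reagent acting on the C5–H alkyne.

Step 13
Reactants: 23 (3S,4S,6S,7S)-1-bromo-6-ethynyl-3,7,11-trimethyldodec-10-en-1-yn-4-ol
Product: 24 (3S,4S,6S,7S)-1-bromo-6-ethynyl-3,7,11-trimethyldodec-10-en-1-yn-4-yl acetate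
Conditions: Ac2O, pyridine, DMAP (cat.), CH2Cl2, rt
Reagents that add atoms: acetic anhydride, CC(=O)OC(C)=O
Why: DMAP-catalysed acetylation installs the C2 acetate with retention while no phenol is yet present, so no later differentiation of hydroxyl groups is needed.

Step 14
Reactants: 24 (3S,4S,6S,7S)-1-bromo-6-ethynyl-3,7,11-trimethyldodec-10-en-1-yn-4-yl acetate; 25 propargyl acetate
Product: 27 (1S,2S,4S)-2-acetoxy-6-(acetoxymethyl)-8-bromo-1-methyl-4-[(S)-6-methylhept-5-en-2-yl]-1,2,3,4-tetrahydronaphthalene, via ruthenacyclopentadiene 26 (not isolated)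
Conditions: Cp*RuCl(cod) (10 mol %), 25 (5 equiv), ClCH2CH2Cl, Ar, rt → 50 °C, slow addition of 24
Reagents that add atoms: Cp*RuCl(cod), [Cl-].[Ru+2].Cc1c(C)c(C)[c-](C)c1C.C1=CCCC=CCC1 (the Cp*RuCl fragment is carried only by 26)
Why: This is a metal-catalysed [2+2+2] alkyne cyclotrimerisation of the Cp*RuCl diyne/monoalkyne type, known for unsymmetrical and halogen-capped diynes: after loss of cod the two tethered alkynes of 24 bind ruthenium and couple oxidatively to 26, then 25 inserts and reductive elimination releases 27 and the catalyst. The six-membered carbocycle closes in the first event through the C4a–C8a bond with both triple bonds exocyclic to the new ring (exo-dig at each end), helped by the branch points C1, C2 and C4 that fold the four-atom tether, and the benzene ring closes in the second event through C5–C6 and then C7–C8. No stereocentre is created, and the neutral medium leaves the propargylic C1–H and C4–H, the C2 acetate and C11 as they are. The step needs regioselectivity: the incoming alkyne engages the unhindered C5–H end of 26 and turns its acetoxymethyl group away from the bromine on C8, so the arm lands on C6, meta to Br, as is general for this catalyst with diynes substituted at one terminus. It also needs chemoselectivity for cross- over self-trimerisation, which the excess of 25 and the slow addition of 24 provide, while the trisubstituted side-chain alkene is too hindered to bind and the C(sp)–Br bond is not cleaved by Ru(II).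

Step 15
Reactants: 27 (1S,2S,4S)-2-acetoxy-6-(acetoxymethyl)-8-bromo-1-methyl-4-[(S)-6-methylhept-5-en-2-yl]-1,2,3,4-tetrahydronaphthalene
Product: 28 (1S,2S,4S)-2-acetoxy-6-(acetoxymethyl)-1-methyl-4-[(S)-6-methylhept-5-en-2-yl]-8-(4,4,5,5-tetramethyl-1,3,2-dioxaborolan-2-yl)-1,2,3,4-tetrahydronaphthalene
Conditions: B2pin2, XPhos Pd G2 (5 mol %), KOAc, 1,4-dioxane, 80 °C
Reagents that add atoms: bis(pinacolato)diboron, CC1(C)OB(OC1(C)C)B1OC(C)(C)C(C)(C)O1
Why: Miyaura borylation with a bulky monophosphine copes with the ortho-substituted C8–Br bond, acetate is too weak a base to harm either ester, and a monodentate ligand disfavours η3-benzyl ionisation of the C6–CH2OAc group.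

Step 16
Reactants: 28 (1S,2S,4S)-2-acetoxy-6-(acetoxymethyl)-1-methyl-4-[(S)-6-methylhept-5-en-2-yl]-8-(4,4,5,5-tetramethyl-1,3,2-dioxaborolan-2-yl)-1,2,3,4-tetrahydronaphthalene
Product: 29 CNP0210401.1, (1S,2S,4S)-2-acetoxy-6-(acetoxymethyl)-8-hydroxy-1-methyl-4-[(S)-6-methylhept-5-en-2-yl]-1,2,3,4-tetrahydronaphthalene
Conditions: NaBO3·4H2O, THF/H2O (1:1), 0 °C → rt
Reagents that add atoms: sodium perborate tetrahydrate (drawn as the dimeric peroxoborate salt, water of crystallisation omitted), [Na+].[Na+].O[B-]1(O)OO[B-](O)(O)OO1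
Why: Ipso-oxidation of the arylboronate (1,2-aryl shift from boron to oxygen) with mildly basic perborate delivers the C8 phenol without epoxidising the alkene and should be quick enough to spare the two alkyl acetates.

Compound list
1 | (S)-citronellic acid, (S)-3,7-dimethyloct-6-enoic acid | C[C@@H](CCC=C(C)C)CC(=O)O | starting material
2 | (S)-4-benzyloxazolidin-2-one | O=C1N[C@@H](Cc2ccccc2)CO1 | starting material
3 | (S)-3,7-dimethyloct-6-enoic pivalic anhydride (not isolated) | C[C@@H](CCC=C(C)C)CC(=O)OC(=O)C(C)(C)C | intermediate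
4 | (S)-4-benzyl-3-[(S)-3,7-dimethyloct-6-enoyl]oxazolidin-2-one | C[C@@H](CCC=C(C)C)CC(=O)N1[C@@H](Cc2ccccc2)COC1=O | intermediate
5 | tert-butyl bromoacetate | CC(C)(C)OC(=O)CBr | starting material
6 | sodium (Z)-enolate of 4 (not isolated) | [Na+].[O-]/C(=C\[C@@H](C)CCC=C(C)C)N1[C@@H](Cc2ccccc2)COC1=O | intermediate
7 | tert-butyl (3S,4S)-3-{[(S)-4-benzyl-2-oxooxazolidin-3-yl]carbonyl}-4,8-dimethylnon-7-enoate | O=C(N1[C@@H](Cc2ccccc2)COC1=O)[C@H]([C@@H](C)CCC=C(C)C)CC(=O)OC(C)(C)C | intermediate
8 | tert-butyl (3S,4S)-3-(hydroxymethyl)-4,8-dimethylnon-7-enoate | OC[C@H]([C@@H](C)CCC=C(C)C)CC(=O)OC(C)(C)C | intermediate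
9 | tert-butyl (3S,4S)-3-formyl-4,8-dimethylnon-7-enoate | O=C[C@H]([C@@H](C)CCC=C(C)C)CC(=O)OC(C)(C)C | intermediate
10 | tert-butyl (3S,4S)-3-ethynyl-4,8-dimethylnon-7-enoate | C#C[C@H]([C@@H](C)CCC=C(C)C)CC(=O)OC(C)(C)C | intermediate
11 | diisobutylaluminium tert-butyl hemiacetal of 12 (not isolated, hemiacetal carbon undefined) | C#C[C@H]([C@@H](C)CCC=C(C)C)CC(OC(C)(C)C)O[Al](CC(C)C)CC(C)C | intermediate
12 | (3S,4S)-3-ethynyl-4,8-dimethylnon-7-enal | C#C[C@H]([C@@H](C)CCC=C(C)C)CC=O | intermediate
13 | (R)-4-benzyl-3-propionyloxazolidin-2-one | CCC(=O)N1[C@H](Cc2ccccc2)COC1=O | starting material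
14 | (Z)-dibutylboron enolate of 13 (not isolated) | C/C=C(\OB(CCCC)CCCC)N1[C@H](Cc2ccccc2)COC1=O | intermediate
15 | dibutylboron aldolate of 16 (not isolated) | C#C[C@H]([C@@H](C)CCC=C(C)C)C[C@H](OB(CCCC)CCCC)[C@@H](C)C(=O)N1[C@H](Cc2ccccc2)COC1=O | intermediate
16 | (R)-4-benzyl-3-[(2R,3S,5S,6S)-5-ethynyl-3-hydroxy-2,6,10-trimethylundec-9-enoyl]oxazolidin-2-one | C#C[C@H]([C@@H](C)CCC=C(C)C)C[C@H](O)[C@@H](C)C(=O)N1[C@H](Cc2ccccc2)COC1=O | intermediate
17 | (2R,3S,5S,6S)-5-ethynyl-3-hydroxy-N-methoxy-N,2,6,10-tetramethylundec-9-enamide | C#C[C@H]([C@@H](C)CCC=C(C)C)C[C@H](O)[C@@H](C)C(=O)N(C)OC | intermediate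
18 | (2R,3S,5S,6S)-3-(tert-butyldimethylsilyloxy)-5-ethynyl-N-methoxy-N,2,6,10-tetramethylundec-9-enamide | C#C[C@H]([C@@H](C)CCC=C(C)C)C[C@H](O[Si](C)(C)C(C)(C)C)[C@@H](C)C(=O)N(C)OC | intermediate
19 | diisobutylaluminium adduct of 18 (not isolated, adduct carbon undefined) | C#C[C@H]([C@@H](C)CCC=C(C)C)C[C@H](O[Si](C)(C)C(C)(C)C)[C@@H](C)C(O[Al](CC(C)C)CC(C)C)N(C)OC | intermediate
20 | (2R,3S,5S,6S)-3-(tert-butyldimethylsilyloxy)-5-ethynyl-2,6,10-trimethylundec-9-enal | C#C[C@H]([C@@H](C)CCC=C(C)C)C[C@H](O[Si](C)(C)C(C)(C)C)[C@@H](C)C=O | intermediate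
21 | (3S,4S,6S,7S)-1,1-dibromo-4-(tert-butyldimethylsilyloxy)-6-ethynyl-3,7,11-trimethyldodeca-1,10-diene | C#C[C@H]([C@@H](C)CCC=C(C)C)C[C@H](O[Si](C)(C)C(C)(C)C)[C@@H](C)C=C(Br)Br | intermediate
22 | (3S,4S,6S,7S)-1,1-dibromo-6-ethynyl-3,7,11-trimethyldodeca-1,10-dien-4-ol (not isolated) | C#C[C@H]([C@@H](C)CCC=C(C)C)C[C@H](O)[C@@H](C)C=C(Br)Br | intermediate
23 | (3S,4S,6S,7S)-1-bromo-6-ethynyl-3,7,11-trimethyldodec-10-en-1-yn-4-ol | C#C[C@H]([C@@H](C)CCC=C(C)C)C[C@H](O)[C@@H](C)C#CBr | intermediate
24 | (3S,4S,6S,7S)-1-bromo-6-ethynyl-3,7,11-trimethyldodec-10-en-1-yn-4-yl acetate (bromodiyne, key-step precursor) | C#C[C@H]([C@@H](C)CCC=C(C)C)C[C@H](OC(C)=O)[C@@H](C)C#CBr | intermediate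
25 | propargyl acetate (prop-2-yn-1-yl acetate) | C#CCOC(C)=O | starting material
26 | Cp*RuCl ruthenacyclopentadiene, Ru bound to C5 and C8, C4a–C8a bond formed (not isolated) | BrC1=C2[C@H](C)[C@@H](OC(C)=O)C[C@@H]([C@@H](C)CCC=C(C)C)C2=C[Ru+]1Cl.Cc1c(C)c(C)[c-](C)c1C | intermediate
27 | (1S,2S,4S)-2-acetoxy-6-(acetoxymethyl)-8-bromo-1-methyl-4-[(S)-6-methylhept-5-en-2-yl]-1,2,3,4-tetrahydronaphthalene (key-step product) | CC(=O)OCc1cc(Br)c2c(c1)[C@H]([C@@H](C)CCC=C(C)C)C[C@H](OC(C)=O)[C@H]2C | intermediate
28 | 8-(pinacolboryl) analogue of 27 | CC(=O)OCc1cc(B3OC(C)(C)C(C)(C)O3)c2c(c1)[C@H]([C@@H](C)CCC=C(C)C)C[C@H](OC(C)=O)[C@H]2C | intermediate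
29 | CNP0210401.1, (1S,2S,4S)-2-acetoxy-6-(acetoxymethyl)-8-hydroxy-1-methyl-4-[(S)-6-methylhept-5-en-2-yl]-1,2,3,4-tetrahydronaphthalene | CC(=O)OCc1cc(O)c2c(c1)[C@H]([C@@H](C)CCC=C(C)C)C[C@H](OC(C)=O)[C@H]2C | target

Total step count: 16. Longest linear sequence: 16 steps (1 → 29); 2, 5, 13 and 25 are purchased.

Steps most likely to fail

Step 14.
- **What may go wrong:** Oxidative coupling across a four-atom tether is slower than across a three-atom one, so self-trimerisation of 25 and dimerisation of 24 may overtake the cross reaction. The size difference between Br and H may also fail to hold the orientation of insertion.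
- **Fallback, from 24 back to 27:** The third alkyne is made intramolecular through a traceless silicon link at C5, which forms the same three bonds but fixes C6 next to C5 by ring size. Zinc triflate-promoted C-silylation of the terminal alkyne (i-Pr2SiHCl, Zn(OTf)2, Et3N, CH2Cl2, rt) would give the C5-diisopropylsilyl bromodiyne acetate F1. Ruthenium-catalysed dehydrogenative alcoholysis of its Si–H bond with propargyl alcohol ([RuCl2(p-cymene)]2 cat., CH2Cl2, rt) would give the propargyloxysilyl triyne F2. Cp*RuCl(cod) in ClCH2CH2Cl would then couple the 1,6-related pair C4a≡C5/C6≡C7 first and take in the bromoalkyne last, giving the tricyclic benzoxasilole F3. TBAF in THF would cleave Si–O and protodesilylate C5 to the 6-hydroxymethyl bromide F4. Ac2O/pyridine, which also restores any C2 acetate lost to fluoride, returns 27.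

Step 12.
- **What may go wrong:** Once C2–O is unmasked in a basic fluoride medium it may add to the halogenated π system (5-endo closure to a bromodihydrofuran), or the elimination may stall.
- **Fallback, from 21 back to 23:** The two events are separated and each is run by a different mechanism. With the silyl ether still in place, a hindered amide base (NaHMDS, 2.2 equiv to allow for C5–H, THF, −78 °C) would bring about E2 loss of HBr to the silyl-protected bromodiyne F5. Acidic fluoride (HF·pyridine, THF, 0 °C), under which no alkoxide arises next to the bromoalkyne, would then free 23.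

Step 15.
- **What may go wrong:** Oxidative addition and transmetalation may be slow at the C8–Br bond, which is flanked by the C1 methine, with protodebromination as the outlet. Pd(0) may also ionise the benzylic C6–CH2OAc group.
- **Fallback, from 27 directly to 29 (28 and step 16 are bypassed):** C–O coupling replaces C–B coupling, with an oxime as hydroxide surrogate. (E)-Benzaldoxime, tBuBrettPhos Pd G3 and Cs2CO3 in DMF at 80 °C would give the O-aryl benzaldoxime F6. This fragments under the same anhydrous carbonate conditions into benzonitrile and the phenoxide of 29, and a mildly acidic work-up gives 29 with the acetates never meeting hydroxide or peroxide.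

Further compounds
F1 | step 14 | (3S,4S,6S,7S)-1-bromo-6-[(diisopropylsilyl)ethynyl]-3,7,11-trimethyldodec-10-en-1-yn-4-yl acetate | CC(C)[SiH](C(C)C)C#C[C@H]([C@@H](C)CCC=C(C)C)C[C@H](OC(C)=O)[C@@H](C)C#CBr
F2 | step 14 | (3S,4S,6S,7S)-1-bromo-6-{[diisopropyl(prop-2-yn-1-yloxy)silyl]ethynyl}-3,7,11-trimethyldodec-10-en-1-yn-4-yl acetate | C#CCO[Si](C(C)C)(C(C)C)C#C[C@H]([C@@H](C)CCC=C(C)C)C[C@H](OC(C)=O)[C@@H](C)C#CBr
F3 | step 14 | tricyclic benzoxasilole: analogue of 27 with C5–Si(i-Pr)2–O–CH2–C6 ring in place of C5–H and C6–CH2OAc | CC(C)[Si]1(C(C)C)OCc2cc(Br)c3c(c21)[C@H]([C@@H](C)CCC=C(C)C)C[C@H](OC(C)=O)[C@H]3C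
F4 | step 14 | (1S,2S,4S)-2-acetoxy-8-bromo-6-(hydroxymethyl)-1-methyl-4-[(S)-6-methylhept-5-en-2-yl]-1,2,3,4-tetrahydronaphthalene | OCc1cc(Br)c2c(c1)[C@H]([C@@H](C)CCC=C(C)C)C[C@H](OC(C)=O)[C@H]2C
F5 | step 12 | (3S,4S,6S,7S)-1-bromo-4-(tert-butyldimethylsilyloxy)-6-ethynyl-3,7,11-trimethyldodec-10-en-1-yne | C#C[C@H]([C@@H](C)CCC=C(C)C)C[C@H](O[Si](C)(C)C(C)(C)C)[C@@H](C)C#CBr
F6 | step 15 | O-aryl (E)-benzaldoxime: analogue of 27 with C8–O–N=CHPh in place of C8–Br | CC(=O)OCc1cc(O/N=C/c3ccccc3)c2c(c1)[C@H]([C@@H](C)CCC=C(C)C)C[C@H](OC(C)=O)[C@H]2C
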